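The numbers in the tables are calculated with constants of no real substance.

**Side exits.** In a one-step world all reacted solid substrate becomes target, and protic impurity has no say. In the flasks here, dissolved starting material can also go to side product or be quenched. So I work with the fraction kept from quenching, and the decision is whether the four charges below can stand or the high-impurity flasks need changing.

| flask | solid substrate | protic impurity | remark | time |
|---|---|---|---|---|
| teal | 0.050 M | 0.0017 M | run made earlier |  |
| blue | 0.050 M | 0.070 M | run made earlier |  |
| Friday's | 0.050 M | 0.00300 M |  | 10 min |
| Tuesday's | 0.050 M | 0.0100 M |  | 10 min |
| Thursday's | 0.050 M | 0.0300 M |  | 10 min |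
| Monday's | 0.050 M | 0.100 M |  | 10 min |

| run | time / min | target / % |
|---|---|---|
| teal | 0.833 | 2 |
| teal | 1.50 | 4 |
| teal | 2.50 | 7 |
| teal | 3.00 | 6 |
| teal | 4.00 | 12 |
| teal | 5.00 | 10 |
| blue | 0.333 | 2 |
| blue | 1.00 | 3 |
| blue | 2.00 | 5 |
| blue | 2.50 | 5 |
| blue | 4.00 | 12 |
| blue | 5.00 | 11 |

(standard deviation of a reading: 1.5 percentage points)

* amount of target at the end, in percent of the solid substrate charged for Friday's, Tuesday's, Thursday's, Monday's, in this order
* how the row runs (falls all the way / rises all the way / hardly changes / falls, then rises / rises, then falls)

- given per volume of solution although it is solid: solid substrate
- what may be going on: starting material -> target; starting material -> side product; solid substrate <-> starting material; starting material + protic impurity -> quenched substrate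
- at the start none of the solid substrate is in solution
- "hardly changes" means that all values lie within two and a half points (for a concentration: within two and a half percent of the largest)

**Reading the runs.** The teal and blue runs share 3 times: 2.50 min, 4.00 min and 5.00 min. Summed over these, the blue readings are 0.966 of the teal ones, give or take 0.127. I define the quench weight as the quenched share over the kept share, per unit of [protic impurity], a selectivity factor. Taking [protic impurity] as its charge, the fraction kept is then one over (one plus weight times [protic impurity]). This reading gives a weight of 0.523 /M, so Monday's flask should keep 0.952 of what Friday's keeps. At the forecast's level, that is a fall of 1.1 percentage points.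

**The decision.** Two standard errors allow a weight of 5.92 /M, and then Monday's flask would keep 0.639. The reading leaves that open, so I leave the charges unchanged and keep Monday's flask on the plate as the test of the weight.

**The forecast.** It gives 23%, 23%, 23% and 23%, and says the row hardly changes, since “their target curves overlap within the noise”. I expect a small fall where the forecast has a level row.

**The result.** The flasks give 27.3%, 27.2%, 26.8% and 25.4%, so the row hardly changes.

    starting material → target (k = 0.0150 /s)
    starting material → side product (k = 0.0270 /s)
    solid substrate ⇌ starting material, rate k3*(cs3 - [starting material]) while solid is left; crystals form when [starting material] > cs3 (solubility = 20.0 mM, k = 0.00360 /s)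
    starting material + protic impurity → quenched substrate (k = 0.0370 /M/s)

**Two half-lives.** In Friday's flask at 10.0 min, the half-life of starting material is 110 min by quenching and 0.43 min by the step to side product, a factor of 252. Against Friday's target, the weight gives Monday's flask 0.952 where the flask gives 0.930, and it gives Thursday's flask 0.986 where the flask gives 0.982.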